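**Retrosynthetic overview**
- The acrylic acid comes from a silyl-protected allylic alcohol by late oxidation; the C5 acetate comes from a 4,5-diol.
- Key disconnection C4–C5: reductive ketyl (pinacol) macrocyclisation of a C5 aldehyde onto the C4 methyl ketone closes the 14-membered carbocycle and creates both carbinol centres.
- The tetrahydrofuran (C9–O–C12) comes from 5-exo opening of a Shi epoxide of a Z-C12=C13 alkene by the C9 hydroxyl, which sets C12 and C13.
- The Z-alkene comes from a B-alkyl Suzuki coupling of a (Z)-vinyl iodide (limonene-derived keto aldehyde, C1 from the chiral pool) with a cyclopentene-derived (S)-dienol (C5–C11).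
- Ring order: tetrahydrofuran first, 14-membered carbocycle second.

Assumption (locants used throughout): C1 is the ring carbon carrying the acrylic acid, C4 the methyl carbinol, C5 the acetoxy carbon, C8 the methylidene carbon, C9 and C12 the tetrahydrofuran carbons, C13 the secondary carbinol; the target is (1R,4R,5S,9S,12R,13R). TBDPS = tert-butyldiphenylsilyl.

**Fragment A (C13–C14–C1–C2–C3–C4)**

Step 1
Reactants: 1 (R)-(+)-limonene
Product: 4 2-[(1R)-4-methylcyclohex-3-en-1-yl]prop-2-en-1-ol, via allyllithium 2 (not isolated), via allylboronate 3 (not isolated)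
Conditions: n-BuLi, TMEDA, hexane, 25 °C, 24 h; B(OMe)3, Et2O, −78 °C; then 30% H2O2, aq NaOH, 0 °C to rt
Reagents that add atoms: hydrogen peroxide, OO
Why: TMEDA-activated n-BuLi deprotonates limonene at the isopropenyl methyl to a 2-substituted allyllithium with two identical CH2 termini, and borylation followed by alkaline peroxide oxidation gives the primary allylic alcohol without touching the C1 stereocentre (allylic metalation–borylation–oxidation).

Step 2
Reactants: 4 2-[(1R)-4-methylcyclohex-3-en-1-yl]prop-2-en-1-ol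
Product: 5 tert-butyl({2-[(1R)-4-methylcyclohex-3-en-1-yl]prop-2-en-1-yl}oxy)diphenylsilane
Conditions: TBDPSCl, imidazole, CH2Cl2, 0 °C to rt
Reagents that add atoms: tert-butyl(chloro)diphenylsilane, CC(C)(C)[Si](Cl)(c1ccccc1)c1ccccc1
Why: Silylation of the primary allylic alcohol keeps the future carboxyl carbon as a substituent of an unactivated alkene, which survives the reductive coupling of step 10 where an acrylate would not.

Step 3
Reactants: 5 tert-butyl({2-[(1R)-4-methylcyclohex-3-en-1-yl]prop-2-en-1-yl}oxy)diphenylsilane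
Product: 7 (3R)-3-{3-[(tert-butyldiphenylsilyl)oxy]prop-1-en-2-yl}-6-oxoheptanal, via ozonide 6 (not isolated)
Conditions: O3 (1.0 equiv, Sudan Red 7B end point), CH2Cl2, −78 °C; then PPh3, −78 °C to rt
Reagents that add atoms: ozone, [O-][O+]=O
Why: Ozone attacks the electron-rich trisubstituted ring alkene much faster than the 1,1-disubstituted alkene with an allylic silyloxy group, so one equivalent opens only the ring to the keto aldehyde (chemoselective ozonolysis with reductive work-up).

**Fragment B (C5–C11)**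

Step 4
Reactants: 8 cyclopentene
Product: 11 5,5-dimethoxypentanal, via hydroperoxy aldehyde 9 (not isolated), via hydroperoxy acetal 10 (not isolated)
Conditions: O3, CH2Cl2/MeOH, −78 °C; TsOH·H2O (cat.), rt; NaHCO3; then Me2S
Reagents that add atoms: ozone, [O-][O+]=O; methanol, CO
Why: Methanol traps the carbonyl oxide as a methoxy hydroperoxide, acid acetalises the free aldehyde end, and Me2S reduces the hydroperoxide end to the second aldehyde, giving the differentiated dialdehyde (Schreiber unsymmetrical ozonolysis).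

Step 5
Reactants: 11 5,5-dimethoxypentanal
Product: 12 5,5-dimethoxy-2-methylidenepentanal
Conditions: 37% aq HCHO, pyrrolidine (10 mol%), EtCO2H (10 mol%), i-PrOH, 45 °C
Reagents that add atoms: formaldehyde, C=O
Why: Pyrrolidinium-catalysed Mannich condensation with formaldehyde and loss of the amine installs the α-methylidene group while the acetal survives the weakly acidic medium (organocatalytic α-methylenation).

Step 6
Reactants: 12 5,5-dimethoxy-2-methylidenepentanal
Product: 13 (3S)-7,7-dimethoxy-4-methylidenehept-1-en-3-ol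
Conditions: (CH2=CH)2Zn (made from CH2=CHMgBr and ZnCl2), (−)-3-exo-morpholinoisoborneol (5 mol%), toluene/hexane, −30 to 0 °C; aq NH4Cl
Reagents that add atoms: vinylmagnesium bromide, C=C[Mg]Br
Why: The chiral amino alcohol–zinc complex delivers a vinyl group to the Si face of the aldehyde, which sets C9 as (S) (catalytic asymmetric alkenylzinc 1,2-addition).

**Union, ring formation and end game**

Step 7
Reactants: 7 (3R)-3-{3-[(tert-butyldiphenylsilyl)oxy]prop-1-en-2-yl}-6-oxoheptanal
Product: 14 (5R,7Z)-5-{3-[(tert-butyldiphenylsilyl)oxy]prop-1-en-2-yl}-8-iodonon-7-en-2-one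
Conditions: EtPPh3I, n-BuLi, THF, 0 °C; I2, −78 °C; NaN(SiMe3)2, −78 to −20 °C; then 7, −78 °C to rt
Reagents that add atoms: ethyltriphenylphosphonium iodide, CC[P+](c1ccccc1)(c1ccccc1)c1ccccc1.[I-]; iodine, II
Why: The α-iodo ylide reacts only with the aldehyde at −78 °C and gives the (Z)-2-iodoalkene with iodine cis to the chain under kinetic control (Stork–Zhao-type iodo-Wittig olefination), which fixes the alkene geometry that later decides C12 and C13.

Step 8
Reactants: 13 (3S)-7,7-dimethoxy-4-methylidenehept-1-en-3-ol; 14 (5R,7Z)-5-{3-[(tert-butyldiphenylsilyl)oxy]prop-1-en-2-yl}-8-iodonon-7-en-2-one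
Product: 16 (5R,7Z,11S)-5-{3-[(tert-butyldiphenylsilyl)oxy]prop-1-en-2-yl}-11-hydroxy-15,15-dimethoxy-8-methyl-12-methylidenepentadec-7-en-2-one, via bis(disiamylboryl) adduct 15 (not isolated)
Conditions: 13, (Sia)2BH (made from BH3·THF and 2-methyl-2-butene, 2.1 equiv), THF, 0 °C; then 14, Pd(dppf)Cl2 (10 mol%), AsPh3, Cs2CO3, DMF/H2O, 25 °C
Reagents that add atoms: none
Why: Disiamylborane hydroborates the monosubstituted vinyl group about twenty times faster than a 1,1-disubstituted alkene and puts boron on the terminal carbon, and the primary alkyl group then couples to the vinyl iodide with retention of the Z geometry while the secondary siamyl groups stay on boron (B-alkyl Suzuki–Miyaura coupling); no stereocentre is formed.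

Step 9
Reactants: 16 (5R,7Z,11S)-5-{3-[(tert-butyldiphenylsilyl)oxy]prop-1-en-2-yl}-11-hydroxy-15,15-dimethoxy-8-methyl-12-methylidenepentadec-7-en-2-one
Product: 19 (5R,7R)-5-{3-[(tert-butyldiphenylsilyl)oxy]prop-1-en-2-yl}-7-hydroxy-7-[(2R,5S)-2-methyl-5-(5-oxopent-1-en-2-yl)oxolan-2-yl]heptan-2-one, via epoxide 17 (not isolated), via tetrahydrofuran acetal 18 (not isolated)
Conditions: D-fructose-derived Shi ketone (30 mol%), KHSO5 (as 2KHSO5·KHSO4·K2SO4), K2CO3, Bu4NHSO4, Na2B4O7 buffer, MeCN/dimethoxymethane, 0 °C; extract; then camphorsulfonic acid (20 mol%), acetone/H2O, 25 °C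
Reagents that add atoms: potassium peroxymonosulfate, [K+].[O-]S(=O)(=O)OO; water, O
Why: The Shi dioxirane epoxidises the electron-rich Z-trisubstituted C12=C13 alkene, faster than the two 1,1-disubstituted alkenes with allylic oxygen, from the face that gives the (12S,13R)-epoxide (reagent control, spiro transition state); under acid the C9 hydroxyl opens it 5-exo at the tertiary C12 with inversion to the cis-2,5-tetrahydrofuran with (12R) and (13R) while C9 keeps its configuration, and the acetal is hydrolysed in the same pot (Shi asymmetric epoxidation, then epoxide-opening cyclisation).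

Step 10
Reactants: 19 (5R,7R)-5-{3-[(tert-butyldiphenylsilyl)oxy]prop-1-en-2-yl}-7-hydroxy-7-[(2R,5S)-2-methyl-5-(5-oxopent-1-en-2-yl)oxolan-2-yl]heptan-2-one
Product: 20 (1R,4R,5S,9S,12R,13R)-1-{3-[(tert-butyldiphenylsilyl)oxy]prop-1-en-2-yl}-9,12-epoxy-4,12-dimethyl-8-methylidenecyclotetradecane-4,5,13-triol
Conditions: TiCl3(DME)1.5, Zn(Cu), DME, reflux, 2 h; then 19 by syringe pump over 30 h at 25 °C (final 3 mM); aq K2CO3
Reagents that add atoms: none
Why: Low-valent titanium reduces the aldehyde to a titanium-bound ketyl, a carbonyl carbon of reversed polarity, which adds to the C4 ketone carbon on a titanium template that holds both oxygens syn (McMurry-type intramolecular pinacol coupling, run at 25 °C so that the diol is not deoxygenated) and closes the 14-membered ring pre-folded by the cis-tetrahydrofuran; C4 and C5 are set under substrate control, the mode with the C4 methyl rather than a ring bond anti to C6 giving (4R,5S)-20, which is separated from the other diol isomers.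

Step 11
Reactants: 20 (1R,4R,5S,9S,12R,13R)-1-{3-[(tert-butyldiphenylsilyl)oxy]prop-1-en-2-yl}-9,12-epoxy-4,12-dimethyl-8-methylidenecyclotetradecane-4,5,13-triol
Product: 21 (1R,4R,5S,9S,12R,13R)-1-{3-[(tert-butyldiphenylsilyl)oxy]prop-1-en-2-yl}-9,12-epoxy-4,13-dihydroxy-4,12-dimethyl-8-methylidenecyclotetradecan-5-yl acetate
Conditions: AcCl (1.2 equiv), i-Pr2NEt, Ph2BOCH2CH2NH2 (10 mol%), MeCN, 0 °C to rt
Reagents that add atoms: acetyl chloride, CC(Cl)=O
Why: The borinic acid binds the 4,5-diol as a tetracoordinate borinate and activates its less hindered secondary oxygen towards AcCl, so O5 is acetylated while the isolated, hindered C13 hydroxyl and the tertiary C4 hydroxyl stay free (borinic acid-catalysed regioselective acylation of a 1,2-diol).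

Step 12
Reactants: 21 (1R,4R,5S,9S,12R,13R)-1-{3-[(tert-butyldiphenylsilyl)oxy]prop-1-en-2-yl}-9,12-epoxy-4,13-dihydroxy-4,12-dimethyl-8-methylidenecyclotetradecan-5-yl acetate
Product: 22 (1R,4R,5S,9S,12R,13R)-9,12-epoxy-4,13-dihydroxy-1-(3-hydroxyprop-1-en-2-yl)-4,12-dimethyl-8-methylidenecyclotetradecan-5-yl acetate
Conditions: HF·pyridine, pyridine, THF, 0 °C to rt
Reagents that add atoms: none
Why: Buffered fluoride cleaves the primary silyl ether and leaves the acetate, the tertiary alcohol and the allylic ether untouched (desilylation).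

Step 13
Reactants: 22 (1R,4R,5S,9S,12R,13R)-9,12-epoxy-4,13-dihydroxy-1-(3-hydroxyprop-1-en-2-yl)-4,12-dimethyl-8-methylidenecyclotetradecan-5-yl acetate
Product: 24 target, via enal 23 (not isolated)
Conditions: MnO2, CH2Cl2, 25 °C; filter; then NaClO2, NaH2PO4, 2-methyl-2-butene, t-BuOH/H2O, 0 °C
Reagents that add atoms: sodium chlorite, [Na+].[O-]Cl=O
Why: MnO2 oxidises only the allylic primary alcohol to the 2-substituted acrolein, and buffered chlorite with 2-methyl-2-butene as HOCl scavenger takes the aldehyde to the acid (allylic oxidation, then Pinnick oxidation) without touching the C13 hydroxyl, the acetate or the alkenes.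

**Compound list**

1 | (R)-(+)-limonene, (4R)-1-methyl-4-(prop-1-en-2-yl)cyclohex-1-ene | CC1=CC[C@@H](CC1)C(C)=C | starting material
2 | {2-[(1R)-4-methylcyclohex-3-en-1-yl]prop-2-en-1-yl}lithium | CC1=CC[C@@H](CC1)C(=C)C[Li] | intermediate
3 | dimethyl {2-[(1R)-4-methylcyclohex-3-en-1-yl]prop-2-en-1-yl}boronate | CC1=CC[C@@H](CC1)C(=C)CB(OC)OC | intermediate
4 | 2-[(1R)-4-methylcyclohex-3-en-1-yl]prop-2-en-1-ol | CC1=CC[C@@H](CC1)C(=C)CO | intermediate
5 | tert-butyl({2-[(1R)-4-methylcyclohex-3-en-1-yl]prop-2-en-1-yl}oxy)diphenylsilane | CC1=CC[C@@H](CC1)C(=C)CO[Si](c2ccccc2)(c2ccccc2)C(C)(C)C | intermediate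
6 | secondary ozonide of 5 (1,2,4-trioxolane across the former ring alkene, bridgehead epimers) | CC12CC[C@@H](C(=C)CO[Si](c3ccccc3)(c3ccccc3)C(C)(C)C)CC(O1)OO2 | intermediate
7 | (3R)-3-{3-[(tert-butyldiphenylsilyl)oxy]prop-1-en-2-yl}-6-oxoheptanal | O=CC[C@@H](CCC(C)=O)C(=C)CO[Si](c1ccccc1)(c1ccccc1)C(C)(C)C | intermediate
8 | cyclopentene | C1=CCCC1 | starting material
9 | 5-hydroperoxy-5-methoxypentanal | O=CCCCC(OC)OO | intermediate
10 | 5-hydroperoxy-1,1,5-trimethoxypentane | COC(OC)CCCC(OC)OO | intermediate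
11 | 5,5-dimethoxypentanal | COC(OC)CCCC=O | intermediate
12 | 5,5-dimethoxy-2-methylidenepentanal | COC(OC)CCC(=C)C=O | intermediate
13 | (3S)-7,7-dimethoxy-4-methylidenehept-1-en-3-ol | C=C(CCC(OC)OC)[C@@H](O)C=C | intermediate
14 | (5R,7Z)-5-{3-[(tert-butyldiphenylsilyl)oxy]prop-1-en-2-yl}-8-iodonon-7-en-2-one | C/C(I)=C/C[C@@H](CCC(C)=O)C(=C)CO[Si](c1ccccc1)(c1ccccc1)C(C)(C)C | intermediate
15 | (3S)-1-[bis(3-methylbutan-2-yl)boranyl]-3-{[bis(3-methylbutan-2-yl)boranyl]oxy}-7,7-dimethoxy-4-methylideneheptane | C=C(CCC(OC)OC)[C@@H](OB(C(C)C(C)C)C(C)C(C)C)CCB(C(C)C(C)C)C(C)C(C)C | intermediate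
16 | (5R,7Z,11S)-5-{3-[(tert-butyldiphenylsilyl)oxy]prop-1-en-2-yl}-11-hydroxy-15,15-dimethoxy-8-methyl-12-methylidenepentadec-7-en-2-one | C/C(CC[C@H](O)C(=C)CCC(OC)OC)=C/C[C@@H](CCC(C)=O)C(=C)CO[Si](c1ccccc1)(c1ccccc1)C(C)(C)C | intermediate
17 | (5R)-5-{3-[(tert-butyldiphenylsilyl)oxy]prop-1-en-2-yl}-6-{(2R,3S)-3-[(3S)-3-hydroxy-7,7-dimethoxy-4-methylideneheptyl]-3-methyloxiran-2-yl}hexan-2-one, the (12S,13R)-epoxide | C[C@@]1(CC[C@H](O)C(=C)CCC(OC)OC)O[C@@H]1C[C@@H](CCC(C)=O)C(=C)CO[Si](c2ccccc2)(c2ccccc2)C(C)(C)C | intermediate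
18 | (5R,7R)-5-{3-[(tert-butyldiphenylsilyl)oxy]prop-1-en-2-yl}-7-[(2R,5S)-5-(5,5-dimethoxypent-1-en-2-yl)-2-methyloxolan-2-yl]-7-hydroxyheptan-2-one | COC(OC)CCC(=C)[C@@H]1CC[C@@](C)(O1)[C@H](O)C[C@@H](CCC(C)=O)C(=C)CO[Si](c2ccccc2)(c2ccccc2)C(C)(C)C | intermediate
19 | (5R,7R)-5-{3-[(tert-butyldiphenylsilyl)oxy]prop-1-en-2-yl}-7-hydroxy-7-[(2R,5S)-2-methyl-5-(5-oxopent-1-en-2-yl)oxolan-2-yl]heptan-2-one | O=CCCC(=C)[C@@H]1CC[C@@](C)(O1)[C@H](O)C[C@@H](CCC(C)=O)C(=C)CO[Si](c2ccccc2)(c2ccccc2)C(C)(C)C | intermediate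
20 | (1R,4R,5S,9S,12R,13R)-1-{3-[(tert-butyldiphenylsilyl)oxy]prop-1-en-2-yl}-9,12-epoxy-4,12-dimethyl-8-methylidenecyclotetradecane-4,5,13-triol | C=C(CO[Si](c3ccccc3)(c3ccccc3)C(C)(C)C)[C@@H]1CC[C@@](C)(O)[C@@H](O)CCC(=C)[C@@H]2CC[C@@](C)(O2)[C@H](O)C1 | intermediate
21 | (1R,4R,5S,9S,12R,13R)-1-{3-[(tert-butyldiphenylsilyl)oxy]prop-1-en-2-yl}-9,12-epoxy-4,13-dihydroxy-4,12-dimethyl-8-methylidenecyclotetradecan-5-yl acetate | C=C(CO[Si](c3ccccc3)(c3ccccc3)C(C)(C)C)[C@@H]1CC[C@@](C)(O)[C@@H](OC(C)=O)CCC(=C)[C@@H]2CC[C@@](C)(O2)[C@H](O)C1 | intermediate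
22 | (1R,4R,5S,9S,12R,13R)-9,12-epoxy-4,13-dihydroxy-1-(3-hydroxyprop-1-en-2-yl)-4,12-dimethyl-8-methylidenecyclotetradecan-5-yl acetate | C=C(CO)[C@@H]1CC[C@@](C)(O)[C@@H](OC(C)=O)CCC(=C)[C@@H]2CC[C@@](C)(O2)[C@H](O)C1 | intermediate
23 | (1R,4R,5S,9S,12R,13R)-9,12-epoxy-4,13-dihydroxy-4,12-dimethyl-8-methylidene-1-(3-oxoprop-1-en-2-yl)cyclotetradecan-5-yl acetate | C=C(C=O)[C@@H]1CC[C@@](C)(O)[C@@H](OC(C)=O)CCC(=C)[C@@H]2CC[C@@](C)(O2)[C@H](O)C1 | intermediate
24 | 2-[(1R,4R,5S,9S,12R,13R)-5-acetoxy-9,12-epoxy-4,13-dihydroxy-4,12-dimethyl-8-methylidenecyclotetradecyl]prop-2-enoic acid | C=C(C(=O)O)[C@@H]1CC[C@@](C)(O)[C@@H](OC(C)=O)CCC(=C)[C@@H]2CC[C@@](C)(O2)[C@H](O)C1 | target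

**Step count**
Total: 13 steps. Longest linear sequence: 10 steps (1, 2, 3, 7, 8, 9, 10, 11, 12, 13).

**Three steps most likely to fail**

Step 10 (pinacol macrocyclisation). Both the ring-closure yield and the C4/C5 outcome rest on substrate control, and the (4R,5S) isomer may be a minor component; unwanted diol isomers can be returned to 19 with NaIO4. The fallback sets out from 19 and comes back at 21. The same low-valent titanium reagent at reflux deoxygenates the coupled product to the macrocyclic (4E)-alkene F1 (McMurry olefination). Shi epoxidation with the D-fructose-derived ketone then gives the (4R,5R)-epoxide F2 under reagent control. CsOAc with 18-crown-6 in DMF opens F2 at the secondary carbon C5 with inversion and gives acetate 21 directly, so C4 and C5 are set by the epoxidation and not by the ring closure.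

Step 7 (iodo-Wittig). Yields are usually modest, the keto aldehyde is enolisable, and Z/E erosion is possible. The fallback sets out from 7 and comes back at 16. CBr4 and PPh3 convert the aldehyde into the 1,1-dibromoalkene F3. Negishi monomethylation of the bromide trans to the chain (MeZnCl, Pd(DPEphos)Cl2) gives the (Z)-2-bromoalkene F4. F4 then takes the place of 14 in the coupling with borane 15 (Pd(P(t-Bu)3)2 to avoid geometry scrambling) and gives 16.

Step 6 (asymmetric vinylation). The enantioselectivity on an α-methylidene aldehyde is not assured. The fallback sets out from 12 and comes back at 13. CH2=CHMgBr adds to 12 to give the racemic dienol F5. Burkholderia cepacia lipase with vinyl acetate acetylates the (R)-enantiomer to the (3R)-acetate F6 and leaves the (S)-alcohol 13, which is separated by chromatography.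

**Further compounds**

F1 | step 10 | (1R,4E,9S,12R,13R)-1-{3-[(tert-butyldiphenylsilyl)oxy]prop-1-en-2-yl}-9,12-epoxy-4,12-dimethyl-8-methylidenecyclotetradec-4-en-13-ol | C=C(CO[Si](c3ccccc3)(c3ccccc3)C(C)(C)C)[C@@H]1CC/C(C)=C/CCC(=C)[C@@H]2CC[C@@](C)(O2)[C@H](O)C1
F2 | step 10 | (4R,5R)-4,5-epoxide of F1 | C=C(CO[Si](c4ccccc4)(c4ccccc4)C(C)(C)C)[C@@H]1CC[C@@]2(C)O[C@@H]2CCC(=C)[C@@H]3CC[C@@](C)(O3)[C@H](O)C1
F3 | step 7 | (5R)-8,8-dibromo-5-{3-[(tert-butyldiphenylsilyl)oxy]prop-1-en-2-yl}oct-7-en-2-one | BrC(Br)=CC[C@@H](CCC(C)=O)C(=C)CO[Si](c1ccccc1)(c1ccccc1)C(C)(C)C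
F4 | step 7 | (5R,7Z)-8-bromo-5-{3-[(tert-butyldiphenylsilyl)oxy]prop-1-en-2-yl}non-7-en-2-one | C/C(Br)=C/C[C@@H](CCC(C)=O)C(=C)CO[Si](c1ccccc1)(c1ccccc1)C(C)(C)C
F5 | step 6 | racemic 7,7-dimethoxy-4-methylidenehept-1-en-3-ol | C=C(CCC(OC)OC)C(O)C=C
F6 | step 6 | (3R)-7,7-dimethoxy-4-methylidenehept-1-en-3-yl acetate | C=C(CCC(OC)OC)[C@H](OC(C)=O)C=C
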